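**Retrosynthetic overview**
1. Target 15 ⇒ aromatic acylphloroglucinol 13 + prenyl acetate 14: the C6 quaternary centre is made last by a catalytic asymmetric dearomative prenylation.
2. 13 ⇒ acylmethylphloroglucinol 11 + β-hydroxy aldehyde 7: the Ar–CH2 bond comes from reductive alkylation through an ortho-quinone methide.
3. 7 ⇒ epoxy aldehyde 5 ⇒ enal 4: the key bond is the tertiary carbinol C–O bond, made by epoxidation anti to the isopropenyl group; reductive Cα–O cleavage then unmasks the alcohol.
4. 4 ⇒ (S)-limonene 1 by oxidative ring cleavage and aldol ring contraction. The cyclopentane is formed first; the six-membered ring is the bought phloroglucinol ring and is dearomatized last.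
5. 11 ⇒ 2-methylphloroglucinol 9 + (R)-2-methylbutanoic acid 8 (Friedel–Crafts acylation).

Assumption: (S)-(−)-limonene and (R)-2-methylbutanoic acid are bought as single enantiomers, and the dienone ring is written throughout in the tautomer of the given SMILES.

**Step 1**
Reactants: 1 (S)-(−)-limonene
Product: 3 (3S)-6-oxo-3-(prop-1-en-2-yl)heptanal, via limonene 1,2-oxide 2 (not isolated)
Conditions: mCPBA (1.0 equiv), CH2Cl2, 0 °C; then H5IO6 (1.3 equiv), THF/H2O, 0 → 23 °C
Reagents that add atoms: mCPBA (3-chloroperoxybenzoic acid), O=C(OO)c1cccc(Cl)c1; water, O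
Why: Prilezhaev epoxidation selects the trisubstituted ring alkene over the isopropenyl group, and periodic acid hydrates and cleaves both oxirane diastereomers (glycol cleavage) without touching the stereocentre, which becomes C3 of 3.

**Step 2**
Reactants: 3 (3S)-6-oxo-3-(prop-1-en-2-yl)heptanal
Product: 4 (5R)-2-methyl-5-(prop-1-en-2-yl)cyclopent-1-ene-1-carbaldehyde
Conditions: piperidine (0.2 equiv), AcOH (0.2 equiv), toluene, reflux, Dean–Stark
Reagents that add atoms: none
Why: Amine-catalysed intramolecular aldol condensation (aldehyde enamine onto the methyl ketone, then dehydration) is the classical ring contraction of limonene-derived keto aldehydes, and the non-enolisable stereocentre is retained.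

**Step 3**
Reactants: 4 (5R)-2-methyl-5-(prop-1-en-2-yl)cyclopent-1-ene-1-carbaldehyde
Product: 5 (1R,2R,5S)-5-methyl-2-(prop-1-en-2-yl)-6-oxabicyclo[3.1.0]hexane-1-carbaldehyde
Conditions: 30% aq. H2O2 (3 equiv), NaOH (0.3 equiv), MeOH, 0 °C
Reagents that add atoms: hydrogen peroxide, OO
Why: Weitz–Scheffer nucleophilic epoxidation attacks only the electron-poor enal alkene and closes the oxirane on the face anti to the adjacent isopropenyl group, so the tertiary C–O bond at the methyl-bearing carbon is formed with the required (5S) configuration by substrate control.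

**Step 4**
Reactants: 5 (1R,2R,5S)-5-methyl-2-(prop-1-en-2-yl)-6-oxabicyclo[3.1.0]hexane-1-carbaldehyde
Product: 7 (1R,2S,5S)-2-hydroxy-2-methyl-5-(prop-1-en-2-yl)cyclopentane-1-carbaldehyde, via C1-epimeric aldehyde 6 (not isolated)
Conditions: SmI2 (2.1 equiv), THF/MeOH, −90 °C; pH 7 buffer; then Et3N (0.3 equiv), CH2Cl2, 23 °C
Reagents that add atoms: none
Why: Samarium diiodide reduces the formyl group to a ketyl that cleaves the adjacent Cα–O bond (reductive opening of an α,β-epoxy carbonyl compound) while the tertiary C–O bond is kept; protonation on the open face is expected to give mainly epimer 6, and mild base equilibrates the enolisable C1 to the thermodynamic isomer 7 (formyl trans to both neighbouring carbon substituents and hydrogen-bonded to the cis hydroxyl).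

**Step 5**
Reactants: 8 (R)-2-methylbutanoic acid; 9 2-methylphloroglucinol
Product: 11 (2R)-2-methyl-1-(2,4,6-trihydroxy-3-methylphenyl)butan-1-one, via acid chloride 10 (not isolated)
Conditions: (COCl)2 (1.1 equiv), DMF (cat.), CH2Cl2, 0 → 23 °C; then 9, AlCl3 (3.5 equiv), PhNO2/CH2Cl2, 0 → 23 °C; aq. HCl work-up
Reagents that add atoms: none
Why: Friedel–Crafts C-acylation occurs at one of the two equivalent free positions of the electron-rich triol, and base-free chloride formation plus acylation at or below room temperature should keep the α-stereocentre from enolising (ee to be checked by chiral HPLC).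

**Step 6**
Reactants: 7 (1R,2S,5S)-2-hydroxy-2-methyl-5-(prop-1-en-2-yl)cyclopentane-1-carbaldehyde; 11 (2R)-2-methyl-1-(2,4,6-trihydroxy-3-methylphenyl)butan-1-one
Product: 13 (2R)-1-(2,4,6-trihydroxy-3-{[(1R,2S,5S)-2-hydroxy-2-methyl-5-(prop-1-en-2-yl)cyclopentyl]methyl}-5-methylphenyl)-2-methylbutan-1-one, via ortho-quinone methide 12 (not isolated)
Conditions: L-proline (20 mol %), Hantzsch ester (1.3 equiv), CH2Cl2/EtOH, 23 °C
Reagents that add atoms: none
Why: Proline-mediated Mannich/Knoevenagel-type condensation at the only free ring carbon of 11 gives ortho-quinone methide 12, which the Hantzsch ester reduces by conjugate hydride transfer (three-component reductive alkylation); no new stereocentre is formed, and C1 of the cyclopentane stays in its thermodynamic trans arrangement.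

**Step 7**
Reactants: 13 (the aromatic coupling product of step 6); 14 prenyl acetate
Product: 15 (6R)-3,5-dihydroxy-4-{[(1R,2S,5S)-2-hydroxy-2-methyl-5-(prop-1-en-2-yl)cyclopentyl]methyl}-6-methyl-2-[(2R)-2-methylbutanoyl]-6-(3-methylbut-2-en-1-yl)cyclohexa-2,4-dien-1-one
Conditions: Pd2(dba)3·CHCl3 (2.5 mol %), DACH-phenyl Trost ligand (7.5 mol %, with the enantiomer chosen for (6R)-15), Et3N (1.2 equiv), 14 (1.1 equiv), degassed 1,4-dioxane, 23 °C
Reagents that add atoms: none
Why: Proposed new method: a zerovalent palladium/Trost-ligand asymmetric allylic dearomatization of a fully C-substituted acylphloroglucinol with a prenyl electrophile, in which ionization of 14 gives the 1,1-dimethylallyl palladium cation, the triethylammonium 4-phenoxide of 13 (the most acidic OH, para to the acyl group) is held by hydrogen bonding to a ligand amide N–H, and outer-sphere attack through the methyl-bearing ring carbon (less hindered than the carbon carrying the branched cyclopentylmethyl group) on the unsubstituted allyl terminus gives the linear prenyl group and the (6R) quaternary centre under catalyst control, while any O-prenyl ether is re-ionized and funnelled to the C-alkylated dienone; the closest known reactions are the palladium-catalysed intermolecular asymmetric allylic dearomatization of 1,3-disubstituted 2-naphthols and the racemic base-mediated alkylative dearomatization of 3,5-dialkyl acylphloroglucinols with prenyl bromide.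

**Compound list**
1 | (S)-(−)-limonene, (4S)-1-methyl-4-(prop-1-en-2-yl)cyclohex-1-ene | C=C(C)[C@H]1CCC(C)=CC1 | starting material
2 | (4S)-limonene 1,2-oxide (cis/trans mixture at the oxirane) | C=C(C)[C@H]1CCC2(C)OC2C1 | intermediate
3 | (3S)-6-oxo-3-(prop-1-en-2-yl)heptanal | C=C(C)[C@H](CC=O)CCC(C)=O | intermediate
4 | (5R)-2-methyl-5-(prop-1-en-2-yl)cyclopent-1-ene-1-carbaldehyde | C=C(C)[C@H]1CCC(C)=C1C=O | intermediate
5 | (1R,2R,5S)-5-methyl-2-(prop-1-en-2-yl)-6-oxabicyclo[3.1.0]hexane-1-carbaldehyde | C=C(C)[C@H]1CC[C@]2(C)O[C@]12C=O | intermediate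
6 | (1S,2S,5S)-2-hydroxy-2-methyl-5-(prop-1-en-2-yl)cyclopentane-1-carbaldehyde (C1 epimer of 7) | C=C(C)[C@H]1CC[C@](C)(O)[C@H]1C=O | intermediate
7 | (1R,2S,5S)-2-hydroxy-2-methyl-5-(prop-1-en-2-yl)cyclopentane-1-carbaldehyde | C=C(C)[C@H]1CC[C@](C)(O)[C@@H]1C=O | intermediate
8 | (R)-2-methylbutanoic acid | CC[C@@H](C)C(=O)O | starting material
9 | 2-methylphloroglucinol (2-methylbenzene-1,3,5-triol) | Cc1c(O)cc(O)cc1O | starting material
10 | (R)-2-methylbutanoyl chloride | CC[C@@H](C)C(=O)Cl | intermediate
11 | (2R)-2-methyl-1-(2,4,6-trihydroxy-3-methylphenyl)butan-1-one | CC[C@@H](C)C(=O)c1c(O)cc(O)c(C)c1O | intermediate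
12 | ortho-quinone methide from 11 and 7: 6-alkylidene-3,5-dihydroxy-2-methyl-4-[(2R)-2-methylbutanoyl]cyclohexa-2,4-dien-1-one, alkylidene = [2-hydroxy-2-methyl-5-(prop-1-en-2-yl)cyclopentyl]methylidene with the ring stereocentres of 7 | C=C(C)[C@H]1CC[C@](C)(O)[C@@H]1C=C1C(=O)C(C)=C(O)C(C(=O)[C@H](C)CC)=C1O | intermediate
13 | (2R)-1-(2,4,6-trihydroxy-3-{[(1R,2S,5S)-2-hydroxy-2-methyl-5-(prop-1-en-2-yl)cyclopentyl]methyl}-5-methylphenyl)-2-methylbutan-1-one | C=C(C)[C@H]1CC[C@](C)(O)[C@@H]1Cc1c(O)c(C)c(O)c(C(=O)[C@H](C)CC)c1O | intermediate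
14 | prenyl acetate (3-methylbut-2-en-1-yl acetate) | CC(C)=CCOC(C)=O | starting material
15 | (6R)-3,5-dihydroxy-4-{[(1R,2S,5S)-2-hydroxy-2-methyl-5-(prop-1-en-2-yl)cyclopentyl]methyl}-6-methyl-2-[(2R)-2-methylbutanoyl]-6-(3-methylbut-2-en-1-yl)cyclohexa-2,4-dien-1-one (CNP0299585.1) | C=C(C)[C@H]1CC[C@](C)(O)[C@@H]1CC1=C(O)[C@@](C)(CC=C(C)C)C(=O)C(C(=O)[C@H](C)CC)=C1O | target

**Step count and risks**
Total steps: 7. Longest linear sequence: 6 steps (1 → 3 → 4 → 5 → 7 → 13 → 15); steps 5 is the only step off this line.

The three steps most likely to fail, in order: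

Step 7, the new dearomative prenylation. It may attack the cyclopentylmethyl-bearing ring carbon instead of the methyl-bearing one, stall at O-prenyl ethers, prenylate twice, or give low facial selectivity. The ligand antipode that leads to the (6R) configuration is assigned by a test reaction. The fallback uses known chemistry and sets out from 13: classical alkylative dearomatization with prenyl bromide and NaOMe in MeOH at 0 °C, the lupulone-type C-alkylation of 3,5-dialkyl acylphloroglucinols, gives target 15 together with the (6S)-diastereomer of 15 F3. The two diastereomers are separated by preparative HPLC and the route is rejoined at 15.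

Step 6, the reductive alkylation. The amine catalyst may dehydrate or retro-aldolise the β-hydroxy aldehyde 7, and quinone methide 12 may tautomerise to a 2-alkenylphenol before hydride transfer. The fallback sets out from 7: the tertiary alcohol is silylated (Et3SiOTf, 2,6-lutidine, CH2Cl2, −78 °C) to the triethylsilyl ether of 7 F1, which cannot undergo retro-aldol cleavage. F1 is joined to 11 by the same proline/Hantzsch ester coupling to give the triethylsilyl ether of 13 F2, and HF·pyridine in THF at 0 °C returns to the route at 13.

Step 4, the reductive epoxide opening. The formyl group may be over-reduced or pinacol-coupled, 7 may dehydrate back to 4, and equilibration at C1 may be incomplete. The fallback sets out from keto aldehyde 3: a proline-catalysed intramolecular aldol addition (5-enolexo, DMSO, 23 °C; catalyst enantiomer chosen for the required face) that stops before dehydration gives 7 after chromatographic removal of minor diastereomers. It rejoins the route at 7, bypasses 4 and 5, and makes no new compound (F0).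

Further compounds
F1 | step 6 | triethylsilyl ether of 7, (1R,2S,5S)-2-methyl-5-(prop-1-en-2-yl)-2-(triethylsilyloxy)cyclopentane-1-carbaldehyde | C=C(C)[C@H]1CC[C@](C)(O[Si](CC)(CC)CC)[C@@H]1C=O
F2 | step 6 | triethylsilyl ether of 13 | C=C(C)[C@H]1CC[C@](C)(O[Si](CC)(CC)CC)[C@@H]1Cc1c(O)c(C)c(O)c(C(=O)[C@H](C)CC)c1O
F3 | step 7 | (6S)-diastereomer of 15 | C=C(C)[C@H]1CC[C@](C)(O)[C@@H]1CC1=C(O)[C@](C)(CC=C(C)C)C(=O)C(C(=O)[C@H](C)CC)=C1O
F0 | step 4 | none | none
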